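Time is not the common measure here: the orders are asked at 20 % conversion of the starting material, and by 25.0 min north-east reads 21.8 % of product while south-east reads 14.6 %.

the same everywhere: starting material 0.30 M; free catalyst 10 mol%

| charge | coupling partner | capture agent | remark |
|---|---|---|---|
| south-east | 0.55 equiv | 0.090 M | run made earlier |
| north-east | 2.2 equiv | 0.090 M | run made earlier |
| south-west | 1.1 equiv | 0.18 M | run made earlier |
| flask | 1.10 equiv | 0.0900 M |  |

| run | time / min | product / % |
|---|---|---|
| south-east | 8.00 | 3.8 |
| south-east | 15.0 | 8.3 |
| south-east | 25.0 | 14.6 |
| south-east | 50.0 | 23.7 |
| south-east | 90.0 | 32.5 |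
| north-east | 8.00 | 6.4 |
| north-east | 15.0 | 12.2 |
| north-east | 25.0 | 21.8 |
| north-east | 50.0 | 37.5 |
| north-east | 90.0 | 51.4 |
| south-west | 8.00 | 5.2 |
| south-west | 15.0 | 10.8 |
| south-west | 25.0 | 16.1 |
| south-west | 50.0 | 24.5 |
| south-west | 90.0 | 33.2 |

(scatter of a reading: 0.5 percentage points)

- no earlier run changes the charge of free catalyst; that part of a forecast is a guess

1. apparent order in free catalyst when 20 % of the starting material are converted (percent change of the rate of making product for one percent more free catalyst charged)
2. apparent order in coupling partner when 20 % of the starting material are converted (percent change of the rate of making product for one percent more coupling partner charged)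

Coupling partner comes first. A reagent entering the rate directly would show order one. North-east holds twice this flask's coupling partner and south-east half, so the two runs bracket the flask evenly on a logarithmic scale. Between 25.0 min and 50.0 min, product rises by 0.00364 min⁻¹ of the charge in south-east and 0.00628 min⁻¹ in north-east. The order across a bracket, the logarithm of the slope ratio over the logarithm of the charge ratio, is 0.393. It is a reading at fixed time, standing in for fixed conversion, because north-east product has already reached 21.8 % at the start of the window, more than the mark.

Capture agent comes next. If it removes catalyst, more of it should cost rate later rather than at once. South-west has the flask's coupling partner and twice its capture agent. The geometric mean of the bracket slopes is 0.00478 min⁻¹. The south-west slope over the same window is 0.00336 min⁻¹, lower than that mean. At 8.00 min, however, south-west reads 5.2 % against a bracket mean of 4.93 %. This pattern reads as a catalyst loss growing with time.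

Free catalyst was never varied. My guess is an order a little above one, since a larger charge would reach the mark earlier.

The forecast gives 1.2 for free catalyst and 0.45 for coupling partner, reasoning that “More catalyst would reach 20% sooner, with less of it lost, so the order should be slightly above one.”

The simulation gives 1.3 for free catalyst and 0.42 for coupling partner. In this flask the trapped intermediate, an off-cycle form of the catalyst, holds 12.1 % of the catalyst at 8.00 min and 38.5 % at 40.0 min.

    coupling partner + free catalyst ⇌ catalyst intermediate A (K = 7.10 M⁻¹, k = 4.80 M⁻¹ min⁻¹)
    catalyst intermediate A ⇌ by-product + catalyst intermediate B (K = 0.630 M, k = 0.340 min⁻¹)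
    starting material + catalyst intermediate B → catalyst intermediate C (k = 3.80 M⁻¹ min⁻¹)
    catalyst intermediate C ⇌ free catalyst + product (K = 0.130 M, k = 0.300 min⁻¹)
    catalyst intermediate A + capture agent → trapped intermediate (k = 0.500 M⁻¹ min⁻¹)

This flask makes product at 0.00205 M min⁻¹ at 23.0 min, which is 0.00683 min⁻¹ of the charge. Doubling the coupling partner with the order 0.393 scales that to 0.00898 min⁻¹, and the north-east slope between 15.0 min and 25.0 min reads 0.00960 min⁻¹.

The readings were computed on assumed constants.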